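**Plan**

Numbering (germacrane): lactone O–C6, ring fusion C7, C8 (angelate), C9, C10 (Me, OH), C1, C2, C3=C4 (C15 = CH2OAc), C5; lactone carbons C11 (=C13H2) and C12 (C=O).
Retrosynthesis: the C8 ester and the C8 carbinol configuration are cut first (C8 ketone, hydride delivered from C10–OH). Then the ring bond C7–C8 is cut: the α-methylene lactone C7–C11(=C13)–C12 beside a carbinol carbon is the retron of an allylmetal C13–C11=C7 adding through C7 to a C8 aldehyde, so the seco compound is a 3-(bromomethyl)butenolide (C7=C11, C13–Br) carrying the aldehyde.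
The butenolide is cut at the ester O6–C12 and at C7=C11 (ring-closing metathesis of a 2-(bromomethyl)acrylate of a vinyl carbinol). C3=C4 is cut by Horner–Wadsworth–Emmons logic between a C3 aldehyde (C1–C3, C8–C10) and an α-phosphono-γ-lactone (C4–C7, C15), a temporary ring C15(=O)–O6 that fixes the alkene geometry and is then reduced open.
Forward: two chiral-pool fragments → E-alkylidene lactone → open-chain diol → five-membered butenolide (metathesis) → ten-membered carbocycle (chromium, unveiling C11=C13) → C8 oxidation/reduction → angelate.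
Stereochemistry: C10 from (S)-linalool; C6 from (S)-2-vinyloxirane; C7 from C6 during ring closure (trans lactone); C8 from C10 by 1,3-anti hydride delivery; C3=C4 (ring carbons C2 and C5 cis) from the E-alkylidene lactone; the angelate Z-alkene from angelic acid.

Key step: step 12

Remark: (S)-linalool and (S)-2-vinyloxirane are taken as commercial materials of high enantiomeric purity; locants C1–C15 in the names below follow the germacrane numbering given above.

**Step 1**
Reactants: 1 (S)-linalool
Product: 3 (3S)-3,7-dimethyloct-6-ene-1,3-diol, via B-alkyl-9-BBN adduct 2 (not isolated)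
Conditions: 9-BBN (1.5 equiv), THF, 0 °C → rt; then NaOH (3 M aq.), H2O2 (30 %), 0 °C → rt
Reagents that add atoms: hydrogen peroxide, OO
Why: Hydroboration–oxidation, in which 9-BBN adds only to the monosubstituted vinyl group at its terminal carbon (the trisubstituted alkene and the hindered tertiary hydroxyl react far more slowly) and alkaline peroxide turns the C–B bond of 2 into the primary alcohol, the carbinol stereocentre (the later C10) being untouched.

**Step 2**
Reactants: 3 (3S)-3,7-dimethyloct-6-ene-1,3-diol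
Product: 4 (3S)-3,7-dimethyl-1,3-bis(triethylsilyloxy)oct-6-ene
Conditions: Et3SiOTf (2.5 equiv), 2,6-lutidine, CH2Cl2, −78 → 0 °C
Reagents that add atoms: triethylsilyl triflate, CC[Si](CC)(CC)OS(=O)(=O)C(F)(F)F
Why: Silyl ether formation with the silyl triflate caps the primary and the hindered tertiary hydroxyl in one operation, which later prevents lactol formation and oxa-Michael addition by the tertiary alcohol and masks the future C8 aldehyde.

**Step 3**
Reactants: 4 (3S)-3,7-dimethyl-1,3-bis(triethylsilyloxy)oct-6-ene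
Product: 6 (4S)-4-methyl-4,6-bis(triethylsilyloxy)hexanal, via ozonide 5 (not isolated)
Conditions: O3, CH2Cl2, −78 °C (Sudan red 7B end point); then PPh3, −78 °C → rt
Reagents that add atoms: ozone, [O-][O+]=O
Why: Ozonolysis with reductive work-up cleaves the only alkene of 4 to the C3 aldehyde and acetone without affecting the silyl ethers.

**Step 4**
Reactants: 7 triethyl phosphonoacetate; 8 (S)-2-vinyloxirane
Product: 10 diethyl [(5R)-5-ethenyl-2-oxooxolan-3-yl]phosphonate, via hydroxy ester alkoxide 9 (not isolated)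
Conditions: NaOEt (1.1 equiv), EtOH, 0 → 70 °C; then AcOH
Reagents that add atoms: none
Why: Epoxide opening by a stabilised carbanion followed by lactonisation, in which the sodium enolate of 7 attacks the unhindered terminal CH2 of the vinyl epoxide in an SN2 sense (the stereocentre is not a reaction site and becomes C6 with retention) and alkoxide 9 closes onto the ethyl ester.

**Step 5**
Reactants: 10 diethyl [(5R)-5-ethenyl-2-oxooxolan-3-yl]phosphonate; 6 (4S)-4-methyl-4,6-bis(triethylsilyloxy)hexanal
Product: 11 (3E,5R)-5-ethenyl-3-[(4S)-4-methyl-4,6-bis(triethylsilyloxy)hexylidene]oxolan-2-one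
Conditions: NaH, THF, 0 °C; then 6, 0 °C → rt
Reagents that add atoms: none
Why: Horner–Wadsworth–Emmons olefination of the unbranched aldehyde with the cyclic phosphonate should favour the E-alkylidene lactone (chain anti to the lactone carbonyl, hence cis to C5), which fixes the C3=C4 geometry of the target, any Z isomer being removed by chromatography.

**Step 6**
Reactants: 11 (3E,5R)-5-ethenyl-3-[(4S)-4-methyl-4,6-bis(triethylsilyloxy)hexylidene]oxolan-2-one
Product: 12 (3R,5E,9S)-5-(hydroxymethyl)-9-methyl-9,11-bis(triethylsilyloxy)undeca-1,5-dien-3-ol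
Conditions: i-Bu2AlH (4 equiv), CH2Cl2, −78 → −20 °C; aq. potassium sodium tartrate
Reagents that add atoms: none
Why: 1,2-Reduction of the α-alkylidene lactone with excess aluminium hydride opens the temporary ring to the primary allylic C15 alcohol and the secondary C6 carbinol without touching the alkenes or the silyl ethers.

**Step 7**
Reactants: 12 (3R,5E,9S)-5-(hydroxymethyl)-9-methyl-9,11-bis(triethylsilyloxy)undeca-1,5-dien-3-ol
Product: 13 (2E,6S)-2-[(2R)-2-hydroxybut-3-enyl]-6-methyl-6,8-bis(triethylsilyloxy)oct-2-enyl acetate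
Conditions: AcCl (1.05 equiv), 2,4,6-collidine, CH2Cl2, −78 °C
Reagents that add atoms: acetyl chloride, CC(=O)Cl
Why: Selective acylation, since at −78 °C with the hindered base acetyl chloride acetylates the primary allylic C15 hydroxyl much faster than the secondary C6 hydroxyl.

**Step 8**
Reactants: 13 (2E,6S)-2-[(2R)-2-hydroxybut-3-enyl]-6-methyl-6,8-bis(triethylsilyloxy)oct-2-enyl acetate; 14 2-(bromomethyl)acrylic acid
Product: 15 (3R,5E,9S)-5-(acetoxymethyl)-9-methyl-9,11-bis(triethylsilyloxy)undeca-1,5-dien-3-yl 2-(bromomethyl)prop-2-enoate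
Conditions: 14 (1.5 equiv), DCC, DMAP (5 mol %), CH2Cl2, 0 °C
Reagents that add atoms: none
Why: Steglich esterification (carbodiimide activation, only catalytic DMAP at 0 °C to limit amine attack on the allylic bromide) acylates the remaining secondary allylic alcohol with retention at C6.

**Step 9**
Reactants: 15 (3R,5E,9S)-5-(acetoxymethyl)-9-methyl-9,11-bis(triethylsilyloxy)undeca-1,5-dien-3-yl 2-(bromomethyl)prop-2-enoate
Product: 16 (5R)-5-[(2E,6S)-2-(acetoxymethyl)-6-methyl-6,8-bis(triethylsilyloxy)oct-2-enyl]-3-(bromomethyl)furan-2(5H)-one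
Conditions: second-generation Grubbs catalyst RuCl2(=CHPh)(H2IMes)(PCy3) (5 mol %), toluene (0.01 M), 80 °C
Reagents that add atoms: none
Why: Ring-closing metathesis between the vinyl group and the 1,1-disubstituted acrylate closes the five-membered butenolide (C7=C11) with loss of ethylene, as is known for methacrylate esters of allylic alcohols, the hindered trisubstituted C3=C4 alkene and the allylic bromide being spectators.

**Step 10**
Reactants: 16 (5R)-5-[(2E,6S)-2-(acetoxymethyl)-6-methyl-6,8-bis(triethylsilyloxy)oct-2-enyl]-3-(bromomethyl)furan-2(5H)-one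
Product: 17 (5R)-5-[(2E,6S)-2-(acetoxymethyl)-6,8-dihydroxy-6-methyloct-2-enyl]-3-(bromomethyl)furan-2(5H)-one
Conditions: HF (48 % aq.), MeCN, 0 °C
Reagents that add atoms: none
Why: Acidic fluoride desilylation removes the primary and the tertiary triethylsilyl ether without hydrolysing the allylic bromide, the acetate or the butenolide.

**Step 11**
Reactants: 17 (5R)-5-[(2E,6S)-2-(acetoxymethyl)-6,8-dihydroxy-6-methyloct-2-enyl]-3-(bromomethyl)furan-2(5H)-one
Product: 18 (5R)-5-[(2E,6S)-2-(acetoxymethyl)-6-hydroxy-6-methyl-8-oxooct-2-enyl]-3-(bromomethyl)furan-2(5H)-one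
Conditions: Dess–Martin periodinane, NaHCO3, CH2Cl2, 0 °C → rt
Reagents that add atoms: none
Why: Dess–Martin oxidation converts only the primary alcohol into the C8 aldehyde (the tertiary C10 hydroxyl cannot be oxidised) under buffered, non-nucleophilic conditions that the allylic bromide tolerates.

**Step 12**
Reactants: 18 (5R)-5-[(2E,6S)-2-(acetoxymethyl)-6-hydroxy-6-methyl-8-oxooct-2-enyl]-3-(bromomethyl)furan-2(5H)-one
Product: 20 (3E,6R,7R,8S,10S)-15-acetoxy-8,10-dihydroxygermacra-3,11(13)-dien-6,12-olide, via allylchromium dichloride 19 (not isolated)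
Conditions: CrCl2 (10 equiv), degassed THF, 4 Å molecular sieves, rt, 18 added over 12 h (final 0.003 M); then aq. NH4Cl
Reagents that add atoms: none
Why: CrCl2 (divalent chromium, two equivalents per bromide) reduces the allylic C13–Br bond to the allylchromium dichloride 19 (trivalent chromium), which adds through its γ-carbon C7 to the C8 aldehyde in an SE2' sense via a six-membered Zimmerman–Traxler transition state, so that the double bond moves from C7=C11 to C11=C13 and the α-methylene lactone appears as the ring closes. The closest known reaction types are the Nozaki–Hiyama–Kishi (Barbier) allylation of aldehydes with 3-(bromomethyl)furan-2(5H)-ones and the chromium-mediated macrocyclisation of ω-formyl allylic bromides. The ten-membered carbocycle closes in a 10-exo-trig mode at the carbonyl (the C=O stays outside the new ring). C7 is controlled by the C6 stereocentre: the tether leaves C6 on one face of the planar butenolide and wraps around the C6–C7 edge, so that C8 should bond to C7 anti to C5, which avoids eclipsing C5 and C8 in the forming ring and gives the trans-fused lactone (H6 and H7 anti). C8 is controlled by the chair transition state of the E-locked allylchromium with the tether pseudo-equatorial, which predicts the anti adduct (8S, H7 and H8 anti); this centre is deliberately re-set in steps 13 and 14. The step needs intra- over intermolecular addition (high dilution, slow addition), γ- over α-attack (inherent to allylchromium reagents; α-attack would need a twelve-membered ring) and chemoselective reduction of the bromide (the allylic acetate, the lactone and the free tertiary hydroxyl are inert to CrCl2).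

**Step 13**
Reactants: 20 (3E,6R,7R,8S,10S)-15-acetoxy-8,10-dihydroxygermacra-3,11(13)-dien-6,12-olide
Product: 21 (3E,6R,7S,10S)-15-acetoxy-10-hydroxy-8-oxogermacra-3,11(13)-dien-6,12-olide
Conditions: Dess–Martin periodinane, NaHCO3, CH2Cl2, 0 °C
Reagents that add atoms: none
Why: Dess–Martin oxidation under bicarbonate buffering converts the secondary C8 alcohol into the ketone and leaves the tertiary C10 hydroxyl, the near-neutral conditions being chosen so that C7–H (now α to the ketone) does not enolise and neither C7 nor the exocyclic methylene is scrambled.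

**Step 14**
Reactants: 21 (3E,6R,7S,10S)-15-acetoxy-10-hydroxy-8-oxogermacra-3,11(13)-dien-6,12-olide
Product: 23 (3E,6R,7R,8R,10S)-15-acetoxy-8,10-dihydroxygermacra-3,11(13)-dien-6,12-olide, via alkoxyborohydride 22 (not isolated)
Conditions: Me4NBH(OAc)3 (5 equiv), MeCN/AcOH (1:1), −30 °C
Reagents that add atoms: none
Why: Evans–Saksena hydroxyl-directed reduction, in which the tertiary C10 hydroxyl exchanges an acetate on boron (22) and hydride is delivered intramolecularly to the face of the C8 carbonyl on which O10 lies (also the peripheral face of the ten-membered ring), so that the new C8–OH should be 1,3-anti (trans) to C10–OH as in the target (8R), while this weak acidic hydride leaves the α-methylene lactone, the acetate and C7 untouched.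

**Step 15**
Reactants: 23 (3E,6R,7R,8R,10S)-15-acetoxy-8,10-dihydroxygermacra-3,11(13)-dien-6,12-olide; 24 angelic acid
Product: 25 target CNP0270682.1, (3E,6R,7S,8R,10S)-15-acetoxy-8-angeloyloxy-10-hydroxygermacra-3,11(13)-dien-6,12-olide
Conditions: 24 (3 equiv), 2,4,6-trichlorobenzoyl chloride, Et3N, toluene, rt; then 23, toluene, 75 °C (no DMAP)
Reagents that add atoms: none
Why: Yamaguchi esterification, in which the mixed anhydride of angelic acid and 2,4,6-trichlorobenzoic acid acylates the secondary C8 hydroxyl with retention (the tertiary C10 hydroxyl is too hindered to react), the amine-free heating protocol being chosen to transfer the angeloyl group without Z→E isomerisation to the tiglate.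

**Compound list**

1 | (S)-linalool, (3S)-3,7-dimethylocta-1,6-dien-3-ol | CC(C)=CCC[C@](C)(O)C=C | starting material
2 | B-[(3R)-3-hydroxy-3,7-dimethyloct-6-en-1-yl]-9-borabicyclo[3.3.1]nonane (B-alkyl-9-BBN adduct) | CC(C)=CCC[C@](C)(O)CCB1C2CCCC1CCC2 | intermediate
3 | (3S)-3,7-dimethyloct-6-ene-1,3-diol | CC(C)=CCC[C@](C)(O)CCO | intermediate
4 | (3S)-3,7-dimethyl-1,3-bis(triethylsilyloxy)oct-6-ene | CC(C)=CCC[C@](C)(O[Si](CC)(CC)CC)CCO[Si](CC)(CC)CC | intermediate
5 | ozonide of 4, 3,3-dimethyl-5-[(3S)-3-methyl-3,5-bis(triethylsilyloxy)pentyl]-1,2,4-trioxolane | CC1(C)OOC(CC[C@](C)(O[Si](CC)(CC)CC)CCO[Si](CC)(CC)CC)O1 | intermediate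
6 | (4S)-4-methyl-4,6-bis(triethylsilyloxy)hexanal | O=CCC[C@](C)(O[Si](CC)(CC)CC)CCO[Si](CC)(CC)CC | intermediate
7 | triethyl phosphonoacetate | CCOC(=O)CP(=O)(OCC)OCC | starting material
8 | (S)-2-vinyloxirane, (2S)-2-ethenyloxirane | C=C[C@H]1CO1 | starting material
9 | ethyl (4R)-2-(diethoxyphosphoryl)-4-hydroxyhex-5-enoate (present as its sodium alkoxide, drawn neutral) | CCOC(=O)C(C[C@@H](O)C=C)P(=O)(OCC)OCC | intermediate
10 | diethyl [(5R)-5-ethenyl-2-oxooxolan-3-yl]phosphonate (both C3 epimers) | O=C1O[C@@H](C=C)CC1P(=O)(OCC)OCC | intermediate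
11 | (3E,5R)-5-ethenyl-3-[(4S)-4-methyl-4,6-bis(triethylsilyloxy)hexylidene]oxolan-2-one | O=C1O[C@@H](C=C)C/C1=C\CC[C@](C)(O[Si](CC)(CC)CC)CCO[Si](CC)(CC)CC | intermediate
12 | (3R,5E,9S)-5-(hydroxymethyl)-9-methyl-9,11-bis(triethylsilyloxy)undeca-1,5-dien-3-ol | C=C[C@H](O)C/C(CO)=C\CC[C@](C)(O[Si](CC)(CC)CC)CCO[Si](CC)(CC)CC | intermediate
13 | (2E,6S)-2-[(2R)-2-hydroxybut-3-enyl]-6-methyl-6,8-bis(triethylsilyloxy)oct-2-enyl acetate (C15 mono-acetate of 12) | C=C[C@H](O)C/C(COC(C)=O)=C\CC[C@](C)(O[Si](CC)(CC)CC)CCO[Si](CC)(CC)CC | intermediate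
14 | 2-(bromomethyl)acrylic acid | C=C(CBr)C(=O)O | starting material
15 | (3R,5E,9S)-5-(acetoxymethyl)-9-methyl-9,11-bis(triethylsilyloxy)undeca-1,5-dien-3-yl 2-(bromomethyl)prop-2-enoate | C=C[C@H](OC(=O)C(=C)CBr)C/C(COC(C)=O)=C\CC[C@](C)(O[Si](CC)(CC)CC)CCO[Si](CC)(CC)CC | intermediate
16 | (5R)-5-[(2E,6S)-2-(acetoxymethyl)-6-methyl-6,8-bis(triethylsilyloxy)oct-2-enyl]-3-(bromomethyl)furan-2(5H)-one | BrCC1=C[C@@H](C/C(COC(C)=O)=C\CC[C@](C)(O[Si](CC)(CC)CC)CCO[Si](CC)(CC)CC)OC1=O | intermediate
17 | (5R)-5-[(2E,6S)-2-(acetoxymethyl)-6,8-dihydroxy-6-methyloct-2-enyl]-3-(bromomethyl)furan-2(5H)-one | BrCC1=C[C@@H](C/C(COC(C)=O)=C\CC[C@](C)(O)CCO)OC1=O | intermediate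
18 | (5R)-5-[(2E,6S)-2-(acetoxymethyl)-6-hydroxy-6-methyl-8-oxooct-2-enyl]-3-(bromomethyl)furan-2(5H)-one | BrCC1=C[C@@H](C/C(COC(C)=O)=C\CC[C@](C)(O)CC=O)OC1=O | intermediate
19 | allylchromium dichloride (trivalent chromium) formed from 18 at C13 | Cl[Cr](Cl)CC1=C[C@@H](C/C(COC(C)=O)=C\CC[C@](C)(O)CC=O)OC1=O | intermediate
20 | (3E,6R,7R,8S,10S)-15-acetoxy-8,10-dihydroxygermacra-3,11(13)-dien-6,12-olide (8-epi alcohol, H7 and H8 anti) | C=C1C(=O)O[C@@H]2C/C(COC(C)=O)=C\CC[C@](C)(O)C[C@H](O)[C@@H]12 | intermediate
21 | (3E,6R,7S,10S)-15-acetoxy-10-hydroxy-8-oxogermacra-3,11(13)-dien-6,12-olide | C=C1C(=O)O[C@@H]2C/C(COC(C)=O)=C\CC[C@](C)(O)CC(=O)[C@@H]12 | intermediate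
22 | tetramethylammonium diacetoxy(hydrido)borate ester of the C10 hydroxyl of 21 | C=C1C(=O)O[C@@H]2C/C(COC(C)=O)=C\CC[C@](C)(O[BH-](OC(C)=O)OC(C)=O)CC(=O)[C@@H]12.C[N+](C)(C)C | intermediate
23 | (3E,6R,7R,8R,10S)-15-acetoxy-8,10-dihydroxygermacra-3,11(13)-dien-6,12-olide | C=C1C(=O)O[C@@H]2C/C(COC(C)=O)=C\CC[C@](C)(O)C[C@@H](O)[C@@H]12 | intermediate
24 | angelic acid, (Z)-2-methylbut-2-enoic acid | C/C=C(/C)C(=O)O | starting material
25 | CNP0270682.1, (3E,6R,7S,8R,10S)-15-acetoxy-8-angeloyloxy-10-hydroxygermacra-3,11(13)-dien-6,12-olide | C=C1C(=O)O[C@@H]2C/C(COC(C)=O)=C\CC[C@](C)(O)C[C@@H](OC(=O)/C(C)=C\C)[C@@H]12 | target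

**Step count**

Total steps: 15. Longest linear sequence: 14 steps (1 → 25 through steps 1–3 and 5–15; step 4 makes the second fragment).

**Steps most likely to fail**

Step 12 (ring closure). Intermolecular addition may outrun cyclisation (oligomerisation), C8 may add to the other face of C7 (cis-fused lactone), or the allylmetal may expel the lactone carboxylate by β-elimination. Fallback: the in situ organochromium is replaced by an isolable 2-alkoxycarbonyl allylboronate that cyclises by Lewis-acid-catalysed allylboration without any reductant. Setting out from 15, copper-mediated borylation (B2pin2, CuCl, KOAc, DMF; at the acrylate stage SN2 and SN2' attack give the same product) would give the 2-(pinacolborylmethyl)acrylate F1. Ring-closing metathesis as in step 9 would give the 3-(pinacolborylmethyl)butenolide F2, HF·pyridine in THF the diol F3, and Dess–Martin oxidation the boryl aldehyde F4. With Sc(OTf)3 (10 mol %) in CH2Cl2 at high dilution, F4 should close through the same chair arrangement and, after hydrolysis of the borate, return to the route at 20.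

Step 14 (with the ketone of step 13). Hydride transfer may lose facial selectivity if the boron held on O10 cannot reach C8 in the ring conformation, and C7 of ketone 21 may enolise (epimerisation, or migration of the exocyclic double bond into conjugation). Fallback: steps 13–15 are bypassed by inverting C8 in the acylation itself. Setting out from 20, Mitsunobu esterification with 24 (PPh3, diisopropyl azodicarboxylate, toluene, 0 °C → rt) would pass through the C8 alkoxytriphenylphosphonium angelate F5, which the carboxylate displaces with inversion to give 25 directly; the tertiary C10 hydroxyl does not take part.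

Step 4 (epoxide opening). The enolate may attack the allylic epoxide carbon or add in an SN2' sense, giving regioisomeric lactones. Fallback: the vinyl lactone is made from the chiral pool and phosphorylated afterwards. Commercial (5R)-5-(hydroxymethyl)oxolan-2-one F6 would be oxidised (SO3·pyridine, DMSO, i-Pr2NEt; Parikh–Doering) to (2R)-5-oxooxolane-2-carbaldehyde F7, used at once in a Wittig methylenation (Ph3P=CH2, THF, −78 °C) to give (5R)-5-ethenyloxolan-2-one F8. C-Phosphorylation (LiN(i-Pr)2, 2.2 equiv, ClP(O)(OEt)2, THF, −78 °C; enol phosphate then 1,3-shift to carbon) returns to the route at 10.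

**Further compounds**

F1 | step 12 | (3R,5E,9S)-5-(acetoxymethyl)-9-methyl-9,11-bis(triethylsilyloxy)undeca-1,5-dien-3-yl 2-[(4,4,5,5-tetramethyl-1,3,2-dioxaborolan-2-yl)methyl]prop-2-enoate | C=C[C@H](OC(=O)C(=C)CB1OC(C)(C)C(C)(C)O1)C/C(COC(C)=O)=C\CC[C@](C)(O[Si](CC)(CC)CC)CCO[Si](CC)(CC)CC
F2 | step 12 | (5R)-5-[(2E,6S)-2-(acetoxymethyl)-6-methyl-6,8-bis(triethylsilyloxy)oct-2-enyl]-3-[(4,4,5,5-tetramethyl-1,3,2-dioxaborolan-2-yl)methyl]furan-2(5H)-one | CC1(C)OB(CC2=C[C@@H](C/C(COC(C)=O)=C\CC[C@](C)(O[Si](CC)(CC)CC)CCO[Si](CC)(CC)CC)OC2=O)OC1(C)C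
F3 | step 12 | (5R)-5-[(2E,6S)-2-(acetoxymethyl)-6,8-dihydroxy-6-methyloct-2-enyl]-3-[(4,4,5,5-tetramethyl-1,3,2-dioxaborolan-2-yl)methyl]furan-2(5H)-one | CC1(C)OB(CC2=C[C@@H](C/C(COC(C)=O)=C\CC[C@](C)(O)CCO)OC2=O)OC1(C)C
F4 | step 12 | (5R)-5-[(2E,6S)-2-(acetoxymethyl)-6-hydroxy-6-methyl-8-oxooct-2-enyl]-3-[(4,4,5,5-tetramethyl-1,3,2-dioxaborolan-2-yl)methyl]furan-2(5H)-one | CC1(C)OB(CC2=C[C@@H](C/C(COC(C)=O)=C\CC[C@](C)(O)CC=O)OC2=O)OC1(C)C
F5 | step 14 | C8 alkoxytriphenylphosphonium angelate derived from 20 | C=C1C(=O)O[C@@H]2C/C(COC(C)=O)=C\CC[C@](C)(O)C[C@H](O[P+](c3ccccc3)(c3ccccc3)c3ccccc3)[C@@H]12.C/C=C(/C)C([O-])=O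
F6 | step 4 | (5R)-5-(hydroxymethyl)oxolan-2-one | O=C1O[C@@H](CO)CC1
F7 | step 4 | (2R)-5-oxooxolane-2-carbaldehyde | O=C1O[C@@H](C=O)CC1
F8 | step 4 | (5R)-5-ethenyloxolan-2-one | O=C1O[C@@H](C=C)CC1
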